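The route rests on making the hexasubstituted benzene ring of the chromanone de novo. Its three oxygens (C5, C7, C8a) alternate with three carbon substituents (C4a, C6, C8), which is what the union of a vinylketene with an ynol ether delivers with full regiocontrol. Heating a cyclobutenone with ethoxyacetylene forms the C8a–C4a and C5–C6 bonds and the arene in one operation, leaving a free hydroxyl at C8a, the methoxy group at C7 and a removable ethoxy group at C5. The precursor is a 3-methoxy-2-prenylcyclobutenone whose C4 carries the stereodefined CH(Ph)CH2CO2Me arm of desymmetrised 3-phenylglutarate. Propanoylation, chromone closure, unmasking and a final asymmetric copper hydride reduction finish the cis-2,3-dimethylchromanone.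

Key step: step 5

Remarks on the chemistry (correction, assumption, design):
- Correction: a ketene and a 1-methoxyalkyne give a cyclobutenone with the methoxy group on the ring carbon next to the sp3 carbon and the prenyl group next to the carbonyl. As a substituent this is the 2-methoxy-3-(3-methylbut-2-enyl)-4-oxocyclobut-2-en-1-yl group; the locant set 3-methoxy-2-prenyl would describe the α-methoxy enone, which this chemistry cannot give. Its benzylic centre has the geometry of the target but carries the descriptor S until the neighbouring carbon becomes aromatic.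
- Assumption: the sense of induction in steps 1 and 10 is chosen through the pseudo-enantiomeric alkaloid catalyst and the ligand antipode, and would be fixed on the known hemiester and on a model chromone.
- Design: a cis-2,3-dimethylchroman-4-one epimerises at C3 with base, so the ethyl ether and the methyl ester are removed before the ring stereocentres exist and the reduction is the last step.

Step 1
Reactants: 1 3-phenylglutaric anhydride
Product: 2 (3R)-5-methoxy-5-oxo-3-phenylpentanoic acid
Conditions: MeOH (10 equiv), hydroquinine anthraquinone-1,4-diyl diether [(DHQ)2AQN] (10 mol%), Et2O, −40 °C; dilute HCl wash, recrystallise if needed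
Reagents that add atoms: methanol, CO
Why: Alkaloid-catalysed general-base alcoholysis (desymmetrisation of a prochiral anhydride) distinguishes the two enantiotopic carbonyl groups, so the benzylic stereocentre is set here by catalyst control and the arm left as free acid is the one later built into the benzene ring.

Step 2
Reactants: 2 (3R)-5-methoxy-5-oxo-3-phenylpentanoic acid
Product: 3 methyl (3S)-5-chloro-5-oxo-3-phenylpentanoate
Conditions: (COCl)2 (1.2 equiv), DMF (cat.), CH2Cl2, 0 °C → rt; evaporate, use crude
Reagents that add atoms: oxalyl chloride, O=C(Cl)C(Cl)=O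
Why: Acid chloride formation through the chloroiminium intermediate is routine; the stereocentre is β to both carbonyls and has no acidic proton, and keeping the chloride at or below room temperature avoids collapse to the achiral anhydride.

Step 3
Reactants: 4 chloroacetaldehyde dimethyl acetal; 5 prenyl bromide
Product: 7 1-methoxy-5-methylhex-4-en-1-yne, via sodium methoxyacetylide 6 (not isolated)
Conditions: NaNH2 (3.0 equiv), liq. NH3, −33 °C; then 5 (0.9 equiv), −33 °C; NH4Cl, distil
Reagents that add atoms: none
Why: Threefold action of NaNH2 (loss of HCl, loss of methanol, deprotonation) gives the sodium alkoxyacetylide, which is alkylated at carbon by the primary allylic bromide in an SN2 reaction, the standard access to 1-alkoxyalk-1-ynes.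

Step 4
Reactants: 3 methyl (3S)-5-chloro-5-oxo-3-phenylpentanoate; 7 1-methoxy-5-methylhex-4-en-1-yne
Product: 9 methyl (3S)-3-[2-methoxy-3-(3-methylbut-2-enyl)-4-oxocyclobut-2-en-1-yl]-3-phenylpropanoate (both epimers at the ring carbon), via ketene 8 (not isolated)
Conditions: 3 added over 4 h to 7 (1.5 equiv), Et3N (1.3 equiv), CH2Cl2, rt; filter, chromatography on Et3N-deactivated silica
Reagents that add atoms: none
Why: Dehydrochlorination gives aldoketene 8 in low stationary concentration, and its carbonyl carbon is attacked by the electron-rich prenyl-bearing carbon of the ynol ether in a regioselective ketene–alkyne [2+2] cycloaddition, so the methoxy group ends up β to the ring carbonyl and the side chain at C4; the new ring stereocentre is uncontrolled and irrelevant because step 5 destroys it.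

Step 5
Reactants: 9 methyl (3S)-3-[2-methoxy-3-(3-methylbut-2-enyl)-4-oxocyclobut-2-en-1-yl]-3-phenylpropanoate; 10 ethoxyacetylene
Product: 15 methyl (3R)-3-[4-ethoxy-6-hydroxy-2-methoxy-3-(3-methylbut-2-enyl)phenyl]-3-phenylpropanoate, via vinylketene 11 (not isolated), via 4-vinylcyclobutenone 12 (not isolated), via dienylketene 13 (not isolated), via cyclohexa-2,4-dienone 14 (not isolated)
Conditions: 10 (3 equiv), toluene, sealed tube, 80 °C then 110 °C; then K2CO3, MeOH, rt
Reagents that add atoms: none
Why: Thermal 4π-electrocyclic opening of 9 (both ring epimers converge) gives vinylketene 11, whose ketene carbon is attacked by the nucleophilic unsubstituted carbon of the ynol ether in a regioselective [2+2] cycloaddition that makes the C8a–C4a and C5–C6 bonds of 12; a second 4π opening gives dienylketene 13, and a thermal disrotatory 6π-electrocyclisation closes the six-membered ring between C8 and C8a to dienone 14, which tautomerises to phenol 15. The closest known reaction type is the Danheiser cyclobutenone–alkoxyalkyne benzannulation, and the 3-alkoxy-4-alkenylcyclobutenone through which every such annulation passes shows that alkoxy-substituted cyclobutenones enter this manifold. The substitution pattern follows from bond connectivity and not from any directing effect: the ketene oxygen becomes the only free hydroxyl (O8a), the cyclobutenone methoxy becomes O7 and the alkyne ethoxy becomes O5. No stereocentre is created, and the benzylic centre is carried through unchanged, its descriptor switching from S to R only because its neighbour becomes aromatic. The step needs regioselectivity in the [2+2], secured by the polarisation of the ynol ether; outward rotation of the bulky C4 substituent in the first opening, which keeps the benzylic C–H away from the ketene and out of a 1,5-hydrogen shift; and a temperature at which ethoxyacetylene survives, hence the staged heating in a closed vessel. The K2CO3/MeOH treatment returns any aryl ester of the phenol, or any dihydrocoumarin formed by lactonisation onto the methyl ester, to 15.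

Step 6
Reactants: 15 methyl (3R)-3-[4-ethoxy-6-hydroxy-2-methoxy-3-(3-methylbut-2-enyl)phenyl]-3-phenylpropanoate
Product: 17 methyl (3R)-3-[4-ethoxy-2-hydroxy-6-methoxy-5-(3-methylbut-2-enyl)-3-propanoylphenyl]-3-phenylpropanoate, via difluoroboron chelate 16 (not isolated)
Conditions: (EtCO)2O (3 equiv), BF3·OEt2 (3 equiv), CH2Cl2, 0 °C → rt; then NaOAc, MeOH–H2O, 50 °C
Reagents that add atoms: propanoic anhydride, CCC(=O)OC(=O)CC
Why: Lewis-acid Friedel–Crafts acylation can occur only at the single free ring carbon, which is activated by three oxygens, and the product is held as chelate 16, which ties up the O8a hydroxyl (no lactonisation onto the ester, no second acylation) until the buffered hydrolysis.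

Step 7
Reactants: 17 methyl (3R)-3-[4-ethoxy-2-hydroxy-6-methoxy-5-(3-methylbut-2-enyl)-3-propanoylphenyl]-3-phenylpropanoate
Product: 20 methyl (3R)-3-[5-ethoxy-7-methoxy-2,3-dimethyl-6-(3-methylbut-2-enyl)-4-oxochromen-8-yl]-3-phenylpropanoate, via aryl acetate 18 (not isolated), via 1,3-diketone 19 (not isolated)
Conditions: Ac2O, NaOAc (3 equiv), 140 °C
Reagents that add atoms: acetic anhydride, CC(=O)OC(C)=O
Why: Kostanecki–Robinson annulation: O-acetylation to 18, intramolecular Claisen-type acyl transfer to the ketone α-carbon giving 19, and cyclodehydration onto the regenerated O8a hydroxyl build the pyranone with methyl groups at C2 (from the anhydride) and C3 (from the propanoyl group); the α-methyl group excludes 3-acylation and the ethyl ether on O5 excludes the isomeric ring closure.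

Step 8
Reactants: 20 methyl (3R)-3-[5-ethoxy-7-methoxy-2,3-dimethyl-6-(3-methylbut-2-enyl)-4-oxochromen-8-yl]-3-phenylpropanoate
Product: 22 methyl (3R)-3-[5-hydroxy-7-methoxy-2,3-dimethyl-6-(3-methylbut-2-enyl)-4-oxochromen-8-yl]-3-phenylpropanoate, via dichloroboron chelate 21 (not isolated)
Conditions: BCl3 (2.5 equiv), CH2Cl2, −78 → −10 °C; cold pH 7 buffer
Reagents that add atoms: none
Why: Chelation-controlled ether cleavage: BCl3 binds between the C4 carbonyl oxygen and the peri O5, so only the ethyl group is lost (as chloroethane) to give chelate 21, while the 7-methoxy group, the ester and the prenyl group, which meets no protic acid because the substrate has no OH group, are left alone.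

Step 9
Reactants: 22 methyl (3R)-3-[5-hydroxy-7-methoxy-2,3-dimethyl-6-(3-methylbut-2-enyl)-4-oxochromen-8-yl]-3-phenylpropanoate
Product: 23 (3R)-3-[5-hydroxy-7-methoxy-2,3-dimethyl-6-(3-methylbut-2-enyl)-4-oxochromen-8-yl]-3-phenylpropanoic acid
Conditions: LiOH·H2O (4 equiv), THF–MeOH–H2O, 0 °C → rt; 1 M HCl to pH 3 at 0 °C
Reagents that add atoms: lithium hydroxide, [Li+].[OH-]
Why: Saponification of an unhindered methyl ester; the 2,3-dimethylchromone, further deactivated as its C5 phenoxide, withstands cold hydroxide, the benzylic centre has no acidic proton, and no ring stereocentre exists yet that could epimerise.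

Step 10
Reactants: 23 (3R)-3-[5-hydroxy-7-methoxy-2,3-dimethyl-6-(3-methylbut-2-enyl)-4-oxochromen-8-yl]-3-phenylpropanoic acid
Product: 26 (3R)-3-[(2S,3R)-5-hydroxy-7-methoxy-2,3-dimethyl-6-(3-methylbut-2-enyl)-4-oxo-2,3-dihydrochromen-8-yl]-3-phenylpropanoic acid, via bis-silylated chromone 24 (not isolated), via silyl enol ether 25 (not isolated)
Conditions: Cu(OAc)2 (5 mol%), (R)-DTBM-SEGPHOS (5.5 mol%), (EtO)2MeSiH (6 equiv), THF, 0 → 40 °C; then AcOH, aq. NH4F, THF, 0 °C
Reagents that add atoms: none
Why: Copper hydride-catalysed asymmetric conjugate reduction, a reaction known for chromones: the acid and phenol are first capped by dehydrogenative silylation (24), the ligand-bound copper hydride delivers hydride to one face of C2 (catalyst control fixes C2 as S), the enolate is stored as silyl enol ether 25, and kinetic protonation in the cold buffered work-up comes from the face opposite the pseudo-axial C2 methyl group (substrate control fixes C3 as R, cis), after which no acid or base step can erode the epimerisable centre.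

Compound list
1 | 3-phenylglutaric anhydride (4-phenyloxane-2,6-dione) | O=C1CC(CC(=O)O1)c1ccccc1 | starting material
2 | (3R)-5-methoxy-5-oxo-3-phenylpentanoic acid | OC(=O)C[C@H](CC(=O)OC)c1ccccc1 | intermediate
3 | methyl (3S)-5-chloro-5-oxo-3-phenylpentanoate | ClC(=O)C[C@H](CC(=O)OC)c1ccccc1 | intermediate
4 | chloroacetaldehyde dimethyl acetal (2-chloro-1,1-dimethoxyethane) | COC(CCl)OC | starting material
5 | prenyl bromide (1-bromo-3-methylbut-2-ene) | CC(C)=CCBr | starting material
6 | sodium methoxyacetylide | COC#[C-].[Na+] | intermediate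
7 | 1-methoxy-5-methylhex-4-en-1-yne | COC#CCC=C(C)C | intermediate
8 | methyl (3S)-5-oxo-3-phenylpent-4-enoate (aldoketene) | O=C=C[C@H](CC(=O)OC)c1ccccc1 | intermediate
9 | methyl (3S)-3-[2-methoxy-3-(3-methylbut-2-enyl)-4-oxocyclobut-2-en-1-yl]-3-phenylpropanoate (both epimers at the ring carbon) | COC1=C(CC=C(C)C)C(=O)C1[C@H](CC(=O)OC)c1ccccc1 | intermediate
10 | ethoxyacetylene | CCOC#C | starting material
11 | methyl (3S,4Z)-5-methoxy-6-(3-methylbut-2-enyl)-7-oxo-3-phenylhepta-4,6-dienoate (vinylketene) | O=C=C(CC=C(C)C)/C(OC)=C/[C@H](CC(=O)OC)c1ccccc1 | intermediate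
12 | methyl (3S,4Z)-5-[2-ethoxy-1-(3-methylbut-2-enyl)-4-oxocyclobut-2-en-1-yl]-5-methoxy-3-phenylpent-4-enoate (both epimers at the quaternary ring carbon) | CCOC1=CC(=O)C1(CC=C(C)C)/C(OC)=C/[C@H](CC(=O)OC)c1ccccc1 | intermediate
13 | methyl (3S,4Z,6E)-7-ethoxy-5-methoxy-6-(3-methylbut-2-enyl)-9-oxo-3-phenylnona-4,6,8-trienoate (dienylketene) | O=C=C/C(OCC)=C(CC=C(C)C)\C(OC)=C\[C@H](CC(=O)OC)c1ccccc1 | intermediate
14 | methyl (3S)-3-[4-ethoxy-2-methoxy-3-(3-methylbut-2-enyl)-6-oxocyclohexa-2,4-dien-1-yl]-3-phenylpropanoate (both epimers at the ring sp3 carbon) | CCOC1=CC(=O)C(C(OC)=C1CC=C(C)C)[C@H](CC(=O)OC)c1ccccc1 | intermediate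
15 | methyl (3R)-3-[4-ethoxy-6-hydroxy-2-methoxy-3-(3-methylbut-2-enyl)phenyl]-3-phenylpropanoate | COc1c(CC=C(C)C)c(OCC)cc(O)c1[C@H](CC(=O)OC)c1ccccc1 | intermediate
16 | difluoroboron chelate of ketone 17 (BF2 bridging the phenolate oxygen and the propanoyl oxygen) | CCC1=[O+][B-](F)(F)Oc2c1c(OCC)c(CC=C(C)C)c(OC)c2[C@H](CC(=O)OC)c1ccccc1 | intermediate
17 | methyl (3R)-3-[4-ethoxy-2-hydroxy-6-methoxy-5-(3-methylbut-2-enyl)-3-propanoylphenyl]-3-phenylpropanoate | COc1c(CC=C(C)C)c(OCC)c(C(=O)CC)c(O)c1[C@H](CC(=O)OC)c1ccccc1 | intermediate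
18 | methyl (3R)-3-[2-acetoxy-4-ethoxy-6-methoxy-5-(3-methylbut-2-enyl)-3-propanoylphenyl]-3-phenylpropanoate | COc1c(CC=C(C)C)c(OCC)c(C(=O)CC)c(OC(C)=O)c1[C@H](CC(=O)OC)c1ccccc1 | intermediate
19 | methyl (3R)-3-[4-ethoxy-2-hydroxy-6-methoxy-5-(3-methylbut-2-enyl)-3-(2-methyl-3-oxobutanoyl)phenyl]-3-phenylpropanoate (both epimers at the diketone carbon) | COc1c(CC=C(C)C)c(OCC)c(C(=O)C(C)C(C)=O)c(O)c1[C@H](CC(=O)OC)c1ccccc1 | intermediate
20 | methyl (3R)-3-[5-ethoxy-7-methoxy-2,3-dimethyl-6-(3-methylbut-2-enyl)-4-oxochromen-8-yl]-3-phenylpropanoate | COc1c(CC=C(C)C)c(OCC)c2c(c1[C@H](CC(=O)OC)c1ccccc1)OC(C)=C(C)C2=O | intermediate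
21 | dichloroboron chelate of 22 (BCl2 bridging the C5 phenolate oxygen and the C4 carbonyl oxygen) | COc1c(CC=C(C)C)c2O[B-](Cl)(Cl)[O+]=C3C(C)=C(C)Oc(c1[C@H](CC(=O)OC)c1ccccc1)c23 | intermediate
22 | methyl (3R)-3-[5-hydroxy-7-methoxy-2,3-dimethyl-6-(3-methylbut-2-enyl)-4-oxochromen-8-yl]-3-phenylpropanoate | COc1c(CC=C(C)C)c(O)c2c(c1[C@H](CC(=O)OC)c1ccccc1)OC(C)=C(C)C2=O | intermediate
23 | (3R)-3-[5-hydroxy-7-methoxy-2,3-dimethyl-6-(3-methylbut-2-enyl)-4-oxochromen-8-yl]-3-phenylpropanoic acid | COc1c(CC=C(C)C)c(O)c2c(c1[C@H](CC(=O)O)c1ccccc1)OC(C)=C(C)C2=O | intermediate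
24 | diethoxy(methyl)silyl (3R)-3-[5-[diethoxy(methyl)silyl]oxy-7-methoxy-2,3-dimethyl-6-(3-methylbut-2-enyl)-4-oxochromen-8-yl]-3-phenylpropanoate | COc1c(CC=C(C)C)c(O[Si](C)(OCC)OCC)c2c(c1[C@H](CC(=O)O[Si](C)(OCC)OCC)c1ccccc1)OC(C)=C(C)C2=O | intermediate
25 | diethoxy(methyl)silyl (3R)-3-[(2S)-4,5-bis[diethoxy(methyl)silyloxy]-7-methoxy-2,3-dimethyl-6-(3-methylbut-2-enyl)-2H-chromen-8-yl]-3-phenylpropanoate | COc1c(CC=C(C)C)c(O[Si](C)(OCC)OCC)c2c(c1[C@H](CC(=O)O[Si](C)(OCC)OCC)c1ccccc1)O[C@@H](C)C(C)=C2O[Si](C)(OCC)OCC | intermediate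
26 | (3R)-3-[(2S,3R)-5-hydroxy-7-methoxy-2,3-dimethyl-6-(3-methylbut-2-enyl)-4-oxo-2,3-dihydrochromen-8-yl]-3-phenylpropanoic acid (CNP0172137.1) | COc1c(CC=C(C)C)c(O)c2c(c1[C@H](CC(=O)O)c1ccccc1)O[C@@H](C)[C@@H](C)C2=O | target

Total step count: 10. Longest linear sequence: 9 steps (steps 1, 2, 4, 5, 6, 7, 8, 9, 10 from 3-phenylglutaric anhydride); step 3 is the one-step side branch.

Steps most likely to fail

Step 5. The vinylogous-ester cyclobutenone may open only at temperatures at which ethoxyacetylene is already lost by retro-ene fragmentation to ketene and ethylene, or the donor-substituted vinylketene may oligomerise faster than the ynol ether intercepts it. The fallback generates the ketene without heat. Setting out from 9, hydrolytic cleavage of the strained ring (LiOH, 1.05 equiv, THF–H2O, 0 °C) should give (5R)-3,7-dimethoxy-2-(3-methylbut-2-enyl)-7-oxo-5-phenylhept-2-enoic acid F1, a robust β-methoxyacrylic acid. (COCl)2 with catalytic DMF converts it into methyl (3R)-7-chloro-5-methoxy-6-(3-methylbut-2-enyl)-7-oxo-3-phenylhept-5-enoate F2. Slow addition of Et3N to F2 and 10 (5 equiv) in CH2Cl2 at 0–25 °C generates vinylketene 11 by 1,4-dehydrochlorination and lets it add to the ynol ether in the cold, giving 12. Compound 12 is isolated and heated alone in toluene at 110 °C, passing through 13 and 14 to 15, where the route is rejoined.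

Step 10. Hydride transfer from the bulky chiral catalyst to the tetrasubstituted, donor-substituted C2=C3 bond may be too slow, or facial discrimination at C2 may be poor. The fallback replaces catalyst control by separation. Setting out from 23, reduction with the smaller, more reactive achiral copper hydride formed from Cu(OAc)2, 1,2-bis(diphenylphosphino)benzene and (EtO)2MeSiH passes through 24 to a mixture of 25 and its C2 epimer, diethoxy(methyl)silyl (3R)-3-[(2R)-4,5-bis[diethoxy(methyl)silyloxy]-7-methoxy-2,3-dimethyl-6-(3-methylbut-2-enyl)-2H-chromen-8-yl]-3-phenylpropanoate F3. The same cold buffered protonation then gives 26 together with (3R)-3-[(2R,3S)-5-hydroxy-7-methoxy-2,3-dimethyl-6-(3-methylbut-2-enyl)-4-oxo-2,3-dihydrochromen-8-yl]-3-phenylpropanoic acid F4. Because the benzylic centre is fixed, these two cis acids are diastereomers and are separated by preparative HPLC with an acidic eluent, which rejoins the route at 26.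

Step 6. The BF3–carboxylic acid medium may protonate or acylate the prenyl double bond (with cyclisation onto a flanking ether oxygen), or promote lactonisation of the phenol onto the ester before acylation. The fallback is a neutral, light-driven acyl shift. Setting out from 15, O-acylation (EtCOCl, Et3N, DMAP cat., CH2Cl2, 0 °C) gives methyl (3R)-3-[4-ethoxy-2-methoxy-3-(3-methylbut-2-enyl)-6-propanoyloxyphenyl]-3-phenylpropanoate F5. Photo-Fries rearrangement (254 nm, degassed cyclohexane, quartz, rt) then moves the acyl group to the only free ring carbon, ortho to the oxygen, and rejoins the route at 17.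

Further compounds
F1 | step 5 | (5R)-3,7-dimethoxy-2-(3-methylbut-2-enyl)-7-oxo-5-phenylhept-2-enoic acid | OC(=O)C(CC=C(C)C)=C(OC)C[C@H](CC(=O)OC)c1ccccc1
F2 | step 5 | methyl (3R)-7-chloro-5-methoxy-6-(3-methylbut-2-enyl)-7-oxo-3-phenylhept-5-enoate | ClC(=O)C(CC=C(C)C)=C(OC)C[C@H](CC(=O)OC)c1ccccc1
F3 | step 10 | diethoxy(methyl)silyl (3R)-3-[(2R)-4,5-bis[diethoxy(methyl)silyloxy]-7-methoxy-2,3-dimethyl-6-(3-methylbut-2-enyl)-2H-chromen-8-yl]-3-phenylpropanoate | COc1c(CC=C(C)C)c(O[Si](C)(OCC)OCC)c2c(c1[C@H](CC(=O)O[Si](C)(OCC)OCC)c1ccccc1)O[C@H](C)C(C)=C2O[Si](C)(OCC)OCC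
F4 | step 10 | (3R)-3-[(2R,3S)-5-hydroxy-7-methoxy-2,3-dimethyl-6-(3-methylbut-2-enyl)-4-oxo-2,3-dihydrochromen-8-yl]-3-phenylpropanoic acid | COc1c(CC=C(C)C)c(O)c2c(c1[C@H](CC(=O)O)c1ccccc1)O[C@H](C)[C@H](C)C2=O
F5 | step 6 | methyl (3R)-3-[4-ethoxy-2-methoxy-3-(3-methylbut-2-enyl)-6-propanoyloxyphenyl]-3-phenylpropanoate | COc1c(CC=C(C)C)c(OCC)cc(OC(=O)CC)c1[C@H](CC(=O)OC)c1ccccc1
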